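Ring A is built last. The route rests on cutting C8–C8a and C4a–C5, so that ring A arises from 4-chloro-2,3-dimethoxycyclobutenone and a chiral 6-stannyl dihydropyran that already holds ring B, C2 and C3. In one operation, Stille coupling followed by 4π ring opening and 6π closure creates the whole benzene ring; the cascade exploits the C8a=C4a enol ether bond of ring C as the terminal 2π unit and delivers the C5, C6 and C7 oxygens and the lone C8 hydrogen directly. The precursor is an all-trans 2-aryl-3-methoxy-4-silyloxy-6-tributylstannyl-3,4-dihydro-2H-pyran, made by an asymmetric hetero-Diels–Alder reaction, α-hydroxylation, reduction and C–H stannylation.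

Key step: step 12

Abbreviation: Ar = 4-methoxy-3,5-bis(triisopropylsilyloxy)phenyl.

Assumption: the Ti(OiPr)4/BINOL catalyst is taken to show the facial preference it has in additions of allyl and enol silane nucleophiles to aromatic aldehydes, (S)-BINOL sending the nucleophile to the Si face; should the first run show the opposite sense, (R)-BINOL is used and nothing else changes.

Step 1
Reactants: 1 methyl 3,5-dihydroxy-4-methoxybenzoate
Product: 2 methyl 4-methoxy-3,5-bis(triisopropylsilyloxy)benzoate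
Conditions: TIPSCl, imidazole, DMF, rt → 40 °C
Reagents that add atoms: triisopropylsilyl chloride, CC(C)[Si](Cl)(C(C)C)C(C)C
Why: Standard silyl ether formation on both phenols; the bulky TIPS group is chosen because it resists acid, does not direct ortho-metalation and offers no readily metalated C–H bond in step 9.

Step 2
Reactants: 2 methyl 4-methoxy-3,5-bis(triisopropylsilyloxy)benzoate
Product: 3 [4-methoxy-3,5-bis(triisopropylsilyloxy)phenyl]methanol
Conditions: i-Bu2AlH (2.5 equiv), CH2Cl2, −78 → 0 °C; aq. potassium sodium tartrate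
Reagents that add atoms: none
Why: Hydride reduction of the ester to the benzylic alcohol, which aryl silyl ethers tolerate.

Step 3
Reactants: 3 [4-methoxy-3,5-bis(triisopropylsilyloxy)phenyl]methanol
Product: 4 4-methoxy-3,5-bis(triisopropylsilyloxy)benzaldehyde
Conditions: MnO2 (activated, excess), CH2Cl2, rt
Reagents that add atoms: none
Why: Selective benzylic oxidation that stops at the aldehyde and needs only filtration.

Step 4
Reactants: 4 4-methoxy-3,5-bis(triisopropylsilyloxy)benzaldehyde, 5 (E)-1-methoxy-3-(trimethylsilyloxy)buta-1,3-diene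
Product: 7 (S)-2-Ar-2,3-dihydro-4H-pyran-4-one, via aldol adduct 6 (not isolated)
Conditions: Ti(OiPr)4 (10 mol %), (S)-BINOL (20 mol %), 4 Å MS, Et2O, −20 °C; then TFA, CH2Cl2, 0 °C
Reagents that add atoms: none
Why: Catalytic asymmetric hetero-Diels–Alder reaction in its stepwise Mukaiyama aldol–cyclisation form, in which the chiral titanium BINOLate binds the aldehyde and leaves its Si face open to the diene terminus (this sets C2), and TFA then closes the ring by conjugate addition of the carbinol oxygen with loss of methanol.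

Step 5
Reactants: 7 (S)-2-Ar-2,3-dihydro-4H-pyran-4-one
Product: 9 (2R,3R)-3-hydroxy-2-Ar-2,3-dihydro-4H-pyran-4-one, via sodium enolate 8 (not isolated)
Conditions: NaN(SiMe3)2, THF, −78 °C; then 2-(phenylsulfonyl)-3-phenyloxaziridine, −78 °C; aq. NH4Cl
Reagents that add atoms: 2-(phenylsulfonyl)-3-phenyloxaziridine, O=S(=O)(N1OC1c1ccccc1)c1ccccc1
Why: Enolate hydroxylation with an N-sulfonyloxaziridine; C3 is the only enolisable position and oxygen should be delivered to the enolate face opposite the neighbouring C2 aryl group, giving the 2,3-trans ketol, which is also the thermodynamically preferred diequatorial isomer.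

Step 6
Reactants: 9 (2R,3R)-3-hydroxy-2-Ar-2,3-dihydro-4H-pyran-4-one
Product: 10 (2R,3R)-3-methoxy-2-Ar-2,3-dihydro-4H-pyran-4-one
Conditions: MeI (excess), Ag2O, CH2Cl2, rt → 40 °C, dark
Reagents that add atoms: iodomethane, CI
Why: Purdie methylation alkylates the α-hydroxyl under nearly neutral conditions, so ring opening and loss of aryl silyl ethers are not expected, and C3 stays trans because that isomer is favoured even if the ketone enolises.

Step 7
Reactants: 10 (2R,3R)-3-methoxy-2-Ar-2,3-dihydro-4H-pyran-4-one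
Product: 11 (2R,3S,4R)-3-methoxy-2-Ar-3,4-dihydro-2H-pyran-4-ol (all-trans)
Conditions: NaBH4, CeCl3·7H2O, MeOH/CH2Cl2, −78 → −40 °C
Reagents that add atoms: none
Why: Luche reduction gives 1,2-reduction of the vinylogous ester carbonyl, and axial hydride attack on the half-chair should place the C4 hydroxyl equatorial and trans to the C3 methoxy group (C4 is oxidised again in step 15, so its configuration is not critical).

Step 8
Reactants: 11 (2R,3S,4R)-3-methoxy-2-Ar-3,4-dihydro-2H-pyran-4-ol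
Product: 12 (2R,3R,4R)-3-methoxy-2-Ar-4-(triethylsilyloxy)-3,4-dihydro-2H-pyran
Conditions: TESCl, imidazole, CH2Cl2, 0 °C → rt
Reagents that add atoms: chlorotriethylsilane, CC[Si](Cl)(CC)CC
Why: Standard silylation of the allylic alcohol; the triethylsilyl group carries no Si–CH3 protons that t-BuLi could remove in step 9 and can later be hydrolysed by dilute aqueous acid without touching the aryl TIPS ethers.

Step 9
Reactants: 12 (2R,3R,4R)-3-methoxy-2-Ar-4-(triethylsilyloxy)-3,4-dihydro-2H-pyran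
Product: 14 (2R,3R,4R)-3-methoxy-2-Ar-4-(triethylsilyloxy)-6-(tributylstannyl)-3,4-dihydro-2H-pyran, via alkenyllithium 13 (not isolated)
Conditions: t-BuLi (3 equiv), THF, −78 → 0 °C; then Bu3SnCl, −78 °C → rt
Reagents that add atoms: tributyltin chloride, CCCC[Sn](Cl)(CCCC)CCCC
Why: α-Lithiation of a cyclic enol ether as practised on silyl-protected glycals, in which the sp2 C6–H next to the ring oxygen is removed by t-BuLi with assistance from that oxygen and the alkenyllithium is trapped on carbon by Bu3SnCl.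

Step 10
Reactants: 15 dimethyl squarate (3,4-dimethoxycyclobut-3-ene-1,2-dione)
Product: 16 4-hydroxy-2,3-dimethoxycyclobut-2-en-1-one (racemic)
Conditions: LiAlH(OtBu)3 (1.05 equiv), THF, −78 → −20 °C; aq. NH4Cl
Reagents that add atoms: none
Why: Chemoselective mono-reduction of a cyclobutenedione, where the bulky and mild hydride adds once to one carbonyl and stops at the hydroxycyclobutenone.

Step 11
Reactants: 16 4-hydroxy-2,3-dimethoxycyclobut-2-en-1-one
Product: 17 4-chloro-2,3-dimethoxycyclobut-2-en-1-one (racemic)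
Conditions: PPh3, CCl4, CH2Cl2, 0 °C → rt; used promptly
Reagents that add atoms: carbon tetrachloride, ClC(Cl)(Cl)Cl
Why: Appel reaction converts the activated α-keto allylic alcohol into the chloride under neutral conditions, avoiding the acid that would expel methanol from the vinylogous ester.

Step 12
Reactants: 14 (2R,3R,4R)-3-methoxy-2-Ar-4-(triethylsilyloxy)-6-(tributylstannyl)-3,4-dihydro-2H-pyran, 17 4-chloro-2,3-dimethoxycyclobut-2-en-1-one
Product: 21 (2R,3R,4R)-2-Ar-3,6,7-trimethoxy-4-(triethylsilyloxy)chroman-5-ol, via alkenylcyclobutenone 18 (not isolated), via dienylketene 19 (not isolated), via cyclohexadienone 20 (not isolated)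
Conditions: Pd2(dba)3 (2.5 mol %), tri(2-furyl)phosphine (10 mol %), dioxane, 50 °C; then 100 °C
Reagents that add atoms: none
Why: Zerovalent palladium inserts into the C–Cl bond of 17 to give an oxocyclobutenyl complex of divalent palladium, and transmetalation from tin with reductive elimination at the unsubstituted ring carbon forges C8–C8a (18); at 100 °C the strained ring opens by conrotatory 4π electrocyclic opening to dienylketene 19, whose ketene carbon bonds to C4a in a thermal disrotatory 6π electrocyclisation (20), and tautomerisation gives phenol 21. The closest known reaction type is the Stille coupling of 4-chlorocyclobutenones with alkenylstannanes followed by thermal ring expansion to phenols, together with the Stille coupling of α-stannyl cyclic enol ethers. Ring A, a six-membered carbocycle, is closed by the 6π electrocyclisation, with the C8a=C4a enol ether bond of ring C as the terminal 2π unit. No lasting stereocentre is formed (C4a is sp3 only in 20), and C2, C3 and C4 lie outside the reacting π system. The step needs C–C bond formation at the CH terminus of the oxo-allyl palladium unit, which its lower substitution should secure, and inward rotation of the alkenyl group, which is met because ring opening is reversible and only the inward isomer is drained by cyclisation; the C5-OH, C6-OMe, C7-OMe, C8-H pattern then follows from connectivity alone.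

Step 13
Reactants: 21 (2R,3R,4R)-2-Ar-3,6,7-trimethoxy-4-(triethylsilyloxy)chroman-5-ol
Product: 22 (2R,3R,4R)-2-Ar-3,5,6,7-tetramethoxy-4-(triethylsilyloxy)chroman
Conditions: MeI, K2CO3, acetone, rt → 40 °C
Reagents that add atoms: iodomethane, CI
Why: Williamson methylation of the only free phenol, done while C4 is still sp3 so that the mild base cannot open ring C or epimerise C2 and C3 as it could in a chroman-4-one.

Step 14
Reactants: 22 (2R,3R,4R)-2-Ar-3,5,6,7-tetramethoxy-4-(triethylsilyloxy)chroman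
Product: 23 (2R,3S,4R)-2-Ar-3,5,6,7-tetramethoxychroman-4-ol
Conditions: AcOH/THF/H2O (3:1:1), 0 °C → rt
Reagents that add atoms: none
Why: Acid-catalysed hydrolysis of the secondary triethylsilyl ether, which is far more labile than aryl TIPS ethers; with water as the only nucleophile, any reversible ionisation at the electron-rich benzylic C4 merely returns the alcohol, whose configuration is irrelevant.

Step 15
Reactants: 23 (2R,3S,4R)-2-Ar-3,5,6,7-tetramethoxychroman-4-ol
Product: 24 (2R,3R)-2-Ar-3,5,6,7-tetramethoxychroman-4-one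
Conditions: Dess–Martin periodinane, NaHCO3, CH2Cl2, 0 °C → rt
Reagents that add atoms: none
Why: Dess–Martin oxidation of the secondary benzylic alcohol to the ketone under buffered, non-basic conditions that should leave the new α-stereocentre C3 and the silyl ethers untouched.

Step 16
Reactants: 24 (2R,3R)-2-Ar-3,5,6,7-tetramethoxychroman-4-one
Product: 25 (2R,3R)-2-(3,5-dihydroxy-4-methoxyphenyl)-3,5,6,7-tetramethoxychroman-4-one (target)
Conditions: HF·pyridine, pyridine, THF, 0 °C → rt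
Reagents that add atoms: none
Why: Fluoride cleavage of the two aryl silyl ethers in a buffered acidic medium, which avoids the base-induced ring opening and C2/C3 epimerisation to which dihydroflavonols are prone.

Compound list
1 | methyl 3,5-dihydroxy-4-methoxybenzoate | COC(=O)c1cc(O)c(OC)c(O)c1 | starting material
2 | methyl 4-methoxy-3,5-bis(triisopropylsilyloxy)benzoate | COC(=O)c1cc(O[Si](C(C)C)(C(C)C)C(C)C)c(OC)c(O[Si](C(C)C)(C(C)C)C(C)C)c1 | intermediate
3 | [4-methoxy-3,5-bis(triisopropylsilyloxy)phenyl]methanol | OCc1cc(O[Si](C(C)C)(C(C)C)C(C)C)c(OC)c(O[Si](C(C)C)(C(C)C)C(C)C)c1 | intermediate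
4 | 4-methoxy-3,5-bis(triisopropylsilyloxy)benzaldehyde | O=Cc1cc(O[Si](C(C)C)(C(C)C)C(C)C)c(OC)c(O[Si](C(C)C)(C(C)C)C(C)C)c1 | intermediate
5 | (E)-1-methoxy-3-(trimethylsilyloxy)buta-1,3-diene | CO/C=C/C(=C)O[Si](C)(C)C | starting material
6 | (S,E)-5-Ar-1-methoxy-5-(trimethylsilyloxy)pent-1-en-3-one (aldol adduct) | CO/C=C/C(=O)C[C@@H](c1cc(O[Si](C(C)C)(C(C)C)C(C)C)c(OC)c(O[Si](C(C)C)(C(C)C)C(C)C)c1)O[Si](C)(C)C | intermediate (not isolated)
7 | (S)-2-Ar-2,3-dihydro-4H-pyran-4-one | O=C1C[C@@H](c2cc(O[Si](C(C)C)(C(C)C)C(C)C)c(OC)c(O[Si](C(C)C)(C(C)C)C(C)C)c2)OC=C1 | intermediate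
8 | sodium (S)-2-Ar-2H-pyran-4-olate (sodium enolate) | [Na+].[O-]C1=C[C@@H](c2cc(O[Si](C(C)C)(C(C)C)C(C)C)c(OC)c(O[Si](C(C)C)(C(C)C)C(C)C)c2)OC=C1 | intermediate (not isolated)
9 | (2R,3R)-3-hydroxy-2-Ar-2,3-dihydro-4H-pyran-4-one (2,3-trans) | O=C1[C@H](O)[C@@H](c2cc(O[Si](C(C)C)(C(C)C)C(C)C)c(OC)c(O[Si](C(C)C)(C(C)C)C(C)C)c2)OC=C1 | intermediate
10 | (2R,3R)-3-methoxy-2-Ar-2,3-dihydro-4H-pyran-4-one (2,3-trans) | O=C1[C@H](OC)[C@@H](c2cc(O[Si](C(C)C)(C(C)C)C(C)C)c(OC)c(O[Si](C(C)C)(C(C)C)C(C)C)c2)OC=C1 | intermediate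
11 | (2R,3S,4R)-3-methoxy-2-Ar-3,4-dihydro-2H-pyran-4-ol (all-trans) | C1=C[C@@H](O)[C@H](OC)[C@@H](c2cc(O[Si](C(C)C)(C(C)C)C(C)C)c(OC)c(O[Si](C(C)C)(C(C)C)C(C)C)c2)O1 | intermediate
12 | (2R,3R,4R)-3-methoxy-2-Ar-4-(triethylsilyloxy)-3,4-dihydro-2H-pyran (all-trans) | C1=C[C@@H](O[Si](CC)(CC)CC)[C@H](OC)[C@@H](c2cc(O[Si](C(C)C)(C(C)C)C(C)C)c(OC)c(O[Si](C(C)C)(C(C)C)C(C)C)c2)O1 | intermediate
13 | (2R,3R,4R)-6-lithio-3-methoxy-2-Ar-4-(triethylsilyloxy)-3,4-dihydro-2H-pyran (alkenyllithium) | [Li]C1=C[C@@H](O[Si](CC)(CC)CC)[C@H](OC)[C@@H](c2cc(O[Si](C(C)C)(C(C)C)C(C)C)c(OC)c(O[Si](C(C)C)(C(C)C)C(C)C)c2)O1 | intermediate (not isolated)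
14 | (2R,3R,4R)-3-methoxy-2-Ar-4-(triethylsilyloxy)-6-(tributylstannyl)-3,4-dihydro-2H-pyran (all-trans) | CCCC[Sn](CCCC)(CCCC)C1=C[C@@H](O[Si](CC)(CC)CC)[C@H](OC)[C@@H](c2cc(O[Si](C(C)C)(C(C)C)C(C)C)c(OC)c(O[Si](C(C)C)(C(C)C)C(C)C)c2)O1 | intermediate
15 | dimethyl squarate (3,4-dimethoxycyclobut-3-ene-1,2-dione) | COC1=C(OC)C(=O)C1=O | starting material
16 | 4-hydroxy-2,3-dimethoxycyclobut-2-en-1-one (racemic) | COC1=C(OC)C(O)C1=O | intermediate
17 | 4-chloro-2,3-dimethoxycyclobut-2-en-1-one (racemic) | COC1=C(OC)C(Cl)C1=O | intermediate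
18 | 2,3-dimethoxy-4-[(2R,3R,4R)-3-methoxy-2-Ar-4-(triethylsilyloxy)-3,4-dihydro-2H-pyran-6-yl]cyclobut-2-en-1-one (both epimers at the cyclobutenone CH) | COC1=C(OC)C(C2=C[C@@H](O[Si](CC)(CC)CC)[C@H](OC)[C@@H](c3cc(O[Si](C(C)C)(C(C)C)C(C)C)c(OC)c(O[Si](C(C)C)(C(C)C)C(C)C)c3)O2)C1=O | intermediate (not isolated)
19 | 2,3-dimethoxy-4-[(2R,3R,4R)-3-methoxy-2-Ar-4-(triethylsilyloxy)-3,4-dihydro-2H-pyran-6-yl]buta-1,3-dien-1-one (dienylketene, pyranyl group cis to the ketene) | O=C=C(OC)/C(OC)=C\C1=C[C@@H](O[Si](CC)(CC)CC)[C@H](OC)[C@@H](c2cc(O[Si](C(C)C)(C(C)C)C(C)C)c(OC)c(O[Si](C(C)C)(C(C)C)C(C)C)c2)O1 | intermediate (not isolated)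
20 | (2R,3R,4R)-2-Ar-3,6,7-trimethoxy-4-(triethylsilyloxy)-2,3,4,4a-tetrahydro-5H-chromen-5-one (cyclohexadienone, C4a unassigned) | COC1=C(OC)C(=O)C2[C@@H](O[Si](CC)(CC)CC)[C@H](OC)[C@@H](c3cc(O[Si](C(C)C)(C(C)C)C(C)C)c(OC)c(O[Si](C(C)C)(C(C)C)C(C)C)c3)OC2=C1 | intermediate (not isolated)
21 | (2R,3R,4R)-2-Ar-3,6,7-trimethoxy-4-(triethylsilyloxy)chroman-5-ol (all-trans) | COc1cc2c(c(O)c1OC)[C@@H](O[Si](CC)(CC)CC)[C@H](OC)[C@@H](c3cc(O[Si](C(C)C)(C(C)C)C(C)C)c(OC)c(O[Si](C(C)C)(C(C)C)C(C)C)c3)O2 | intermediate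
22 | (2R,3R,4R)-2-Ar-3,5,6,7-tetramethoxy-4-(triethylsilyloxy)chroman | COc1cc2c(c(OC)c1OC)[C@@H](O[Si](CC)(CC)CC)[C@H](OC)[C@@H](c3cc(O[Si](C(C)C)(C(C)C)C(C)C)c(OC)c(O[Si](C(C)C)(C(C)C)C(C)C)c3)O2 | intermediate
23 | (2R,3S,4R)-2-Ar-3,5,6,7-tetramethoxychroman-4-ol | COc1cc2c(c(OC)c1OC)[C@@H](O)[C@H](OC)[C@@H](c3cc(O[Si](C(C)C)(C(C)C)C(C)C)c(OC)c(O[Si](C(C)C)(C(C)C)C(C)C)c3)O2 | intermediate
24 | (2R,3R)-2-Ar-3,5,6,7-tetramethoxychroman-4-one | COc1cc2c(c(OC)c1OC)C(=O)[C@H](OC)[C@@H](c3cc(O[Si](C(C)C)(C(C)C)C(C)C)c(OC)c(O[Si](C(C)C)(C(C)C)C(C)C)c3)O2 | intermediate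
25 | (2R,3R)-2-(3,5-dihydroxy-4-methoxyphenyl)-3,5,6,7-tetramethoxychroman-4-one | COc1cc2c(c(OC)c1OC)C(=O)[C@H](OC)[C@@H](c1cc(O)c(OC)c(O)c1)O2 | target

Total step count: 16
Longest linear sequence: 14 steps (steps 1–9 and 12–16); steps 10–11 form the two-step side branch to 17.

Steps most likely to fail

1. Step 12. Transfer of the hindered α-alkoxyalkenyl group from tin to palladium may be slow, so that protodestannylation of the stannane and decay of the sensitive chloride outrun the coupling. The fallback sets out from 12: lithiation as in step 9 gives 13, which is transmetalated with ZnCl2 (THF, −78 → 0 °C) to the alkenylzinc chloride F1. Negishi coupling of this with 17 (Pd(PPh3)4, THF, 0 °C → rt) should give alkenylcyclobutenone 18 at a temperature at which it can be freed from metal salts. Separate thermolysis in toluene at 100 °C through 19 and 20 brings the route back at 21.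

2. Step 9. The base may also remove the benzylic C2–H, which is activated by the ring oxygen and ring B, and the resulting anion would expel the C3 methoxy group. The fallback sets out from 12 and avoids strong base at that stage. Hydration of the enol ether (PPh3·HBr cat., wet THF, rt) gives the 2-deoxy lactol F2, and oxidation with Ag2CO3 on Celite (toluene, 80 °C) gives the δ-lactone F3. Enolisation and O-phosphorylation (KN(SiMe3)2, (PhO)2P(O)Cl, THF, −78 °C) give the ketene acetal diphenyl phosphate F4. Palladium-catalysed stannylation ((Me3Sn)2, Pd(PPh3)4, LiCl, THF, 65 °C) gives the trimethylstannyl enol ether F5, which takes the place of 14 in step 12 and comes back to the route at 21.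

3. Step 5. The enolate may open ring C by β-elimination of the ring oxygen, or it may add to the sulfonimine by-product instead of keeping the new hydroxyl. The fallback sets out from 7 and uses no strong base: α′-acetoxylation with Mn(OAc)3 (benzene, 80 °C) should give the trans acetoxy ketone F6. Luche reduction (NaBH4, CeCl3·7H2O, MeOH, −78 °C) gives the acetoxy alcohol F7, and silylation (TESCl, imidazole, CH2Cl2) gives the acetoxy silyl ether F8. Reductive removal of the acetate (i-Bu2AlH, CH2Cl2, −78 °C) gives the C3 alcohol F9, and methylation with MeI/Ag2O returns to the route at 12.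

Further compounds
F1 | step 12 | chloro[(2R,3R,4R)-3-methoxy-2-Ar-4-(triethylsilyloxy)-3,4-dihydro-2H-pyran-6-yl]zinc (alkenylzinc chloride) | Cl[Zn]C1=C[C@@H](O[Si](CC)(CC)CC)[C@H](OC)[C@@H](c2cc(O[Si](C(C)C)(C(C)C)C(C)C)c(OC)c(O[Si](C(C)C)(C(C)C)C(C)C)c2)O1
F2 | step 9 | (4R,5R,6R)-5-methoxy-6-Ar-4-(triethylsilyloxy)tetrahydro-2H-pyran-2-ol (2-deoxy lactol, anomer mixture) | OC1C[C@@H](O[Si](CC)(CC)CC)[C@H](OC)[C@@H](c2cc(O[Si](C(C)C)(C(C)C)C(C)C)c(OC)c(O[Si](C(C)C)(C(C)C)C(C)C)c2)O1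
F3 | step 9 | (4R,5R,6R)-5-methoxy-6-Ar-4-(triethylsilyloxy)tetrahydro-2H-pyran-2-one (δ-lactone) | O=C1C[C@@H](O[Si](CC)(CC)CC)[C@H](OC)[C@@H](c2cc(O[Si](C(C)C)(C(C)C)C(C)C)c(OC)c(O[Si](C(C)C)(C(C)C)C(C)C)c2)O1
F4 | step 9 | (2R,3R,4R)-3-methoxy-2-Ar-4-(triethylsilyloxy)-3,4-dihydro-2H-pyran-6-yl diphenyl phosphate (ketene acetal diphenyl phosphate) | O=P(Oc1ccccc1)(Oc1ccccc1)OC1=C[C@@H](O[Si](CC)(CC)CC)[C@H](OC)[C@@H](c2cc(O[Si](C(C)C)(C(C)C)C(C)C)c(OC)c(O[Si](C(C)C)(C(C)C)C(C)C)c2)O1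
F5 | step 9 | (2R,3R,4R)-3-methoxy-2-Ar-4-(triethylsilyloxy)-6-(trimethylstannyl)-3,4-dihydro-2H-pyran (trimethylstannyl enol ether) | C[Sn](C)(C)C1=C[C@@H](O[Si](CC)(CC)CC)[C@H](OC)[C@@H](c2cc(O[Si](C(C)C)(C(C)C)C(C)C)c(OC)c(O[Si](C(C)C)(C(C)C)C(C)C)c2)O1
F6 | step 5 | (2R,3R)-4-oxo-2-Ar-3,4-dihydro-2H-pyran-3-yl acetate (trans acetoxy ketone) | O=C1[C@H](OC(C)=O)[C@@H](c2cc(O[Si](C(C)C)(C(C)C)C(C)C)c(OC)c(O[Si](C(C)C)(C(C)C)C(C)C)c2)OC=C1
F7 | step 5 | (2R,3S,4R)-4-hydroxy-2-Ar-3,4-dihydro-2H-pyran-3-yl acetate (acetoxy alcohol, all-trans) | C1=C[C@@H](O)[C@H](OC(C)=O)[C@@H](c2cc(O[Si](C(C)C)(C(C)C)C(C)C)c(OC)c(O[Si](C(C)C)(C(C)C)C(C)C)c2)O1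
F8 | step 5 | (2R,3R,4R)-2-Ar-4-(triethylsilyloxy)-3,4-dihydro-2H-pyran-3-yl acetate (acetoxy silyl ether) | C1=C[C@@H](O[Si](CC)(CC)CC)[C@H](OC(C)=O)[C@@H](c2cc(O[Si](C(C)C)(C(C)C)C(C)C)c(OC)c(O[Si](C(C)C)(C(C)C)C(C)C)c2)O1
F9 | step 5 | (2R,3R,4R)-2-Ar-4-(triethylsilyloxy)-3,4-dihydro-2H-pyran-3-ol (C3 alcohol) | C1=C[C@@H](O[Si](CC)(CC)CC)[C@H](O)[C@@H](c2cc(O[Si](C(C)C)(C(C)C)C(C)C)c(OC)c(O[Si](C(C)C)(C(C)C)C(C)C)c2)O1
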